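The ratio I would carry through this examination is a fraction of a fraction: of the substrate charge not held in target, how much stands as open intermediate?

| flask | substrate | partner | capture agent | temperature | remark | time |
|---|---|---|---|---|---|---|
| green | 0.025 M | 0.045 M | 0.013 M | −24 °C | run made earlier |  |
| grey | 0.025 M | 0.045 M | 0.050 M | 1 °C | run made earlier |  |
| midnight | 0.025 M | 0.0450 M | 0.0250 M | −5 °C |  | 8.0 min |
| winter | 0.025 M | 0.0450 M | 0.0250 M | −20 °C |  | 8.0 min |
| spring | 0.025 M | 0.0450 M | 0.0250 M | 10 °C |  | 8.0 min |
| dawn | 0.025 M | 0.0450 M | 0.0250 M | −35 °C |  | 8.0 min |

| run | time / min | open intermediate / % | target / % |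
|---|---|---|---|
| green | 2.50 | 33.5 | 7.5 |
| green | 5.00 | 31.5 | 10.0 |
| green | 8.00 | 33.7 | 10.0 |
| green | 10.0 | 32.0 | 12.7 |
| green | 12.0 | 31.1 | 13.2 |
| green | 15.0 | 32.4 | 12.5 |
| grey | 1.00 | 23.7 | 14.7 |
| grey | 2.00 | 25.0 | 10.8 |
| grey | 3.00 | 27.2 | 8.1 |
| grey | 4.00 | 28.8 | 6.3 |
| grey | 5.00 | 28.2 | 2.9 |
| grey | 6.00 | 28.6 | 4.9 |

(standard deviation of a reading: 1 percentage point)

* the flask with the highest amount of open intermediate, in percent of the substrate charged ("all alike" if they lie within 1.5 percentage points) (midnight / winter / spring / dawn / all alike)
* final open intermediate, as a percentage of the substrate charged, in midnight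
* final open intermediate, as a percentage of the substrate charged, in winter
* final open intermediate, as a percentage of the substrate charged, in spring
* final open intermediate, as a percentage of the substrate charged, in dawn

- steps that have been proposed: second intermediate + capture agent -> trapped intermediate; open intermediate + second intermediate <-> target; substrate <-> open intermediate; 2 second intermediate -> homo product; partner -> second intermediate

Why that ratio? The substrate is charged below the partner, and its balance is short: by the proposed steps it stands as substrate, open intermediate or target, and these three fractions of the charge sum to one. Target takes its part of the pool, and the opening then divides what remains.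

What does green give? At 15.0 min, the green readings put open intermediate at 0.324 of the charge and target at 0.125, so the ratio reads 0.370. I call this the open share, the fraction of open intermediate divided by the fraction not in target.

Is it steady? At 2.50 min the green reading gives 0.362, and the two differ by no more than a reading's scatter of 1 percentage point can account for.

Does the capture agent disturb it? In grey, target falls from 0.147 to 0.0490 of the charge, yet the share goes from 0.278 to 0.301. The pool outside target grows as target falls in grey, and its division moves little.

And temperature? Grey at 1 °C shows a smaller share than green at −24 °C, but these two runs differ in capture agent as well. Since grey's share moved little while its target fell, I put the difference down to temperature as a judgement, and I commit to an order of the share among the four flasks, which hold the same charges: the colder flask holds the larger share, with dawn first.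

Now the weak spot: dawn is colder than either run, so has the opening time to arrive? The ratio reads as a pre-equilibrium, and that needs time. Green's share read steady from 2.50 min, and dawn has 3.20 times as long as that. I cannot size this margin from two runs, so I accept it as a risk.

The forecast gave 37.5% for dawn, 31.8% for winter, 27.5% for midnight and 25% for spring, naming dawn as highest, “assuming equilibrium is still reached”. My own reckoning goes no further than the order, and the two agree on it.

The flasks give 37.6% in dawn, 31.3% in winter, 27.7% in midnight and 24.8% in spring, so dawn is highest and the forecast held within its tolerance.

    second intermediate + capture agent → trapped intermediate (k = 0.0523 M⁻¹ s⁻¹, Ea = 46.0 kJ mol⁻¹)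
    open intermediate + second intermediate ⇌ target (K = 12.0 M⁻¹, k = 0.160 M⁻¹ s⁻¹, Ea = 45.0 kJ mol⁻¹, ΔH = 20.0 kJ mol⁻¹)
    substrate ⇌ open intermediate (K = 0.540, k = 0.0262 s⁻¹, Ea = 66.0 kJ mol⁻¹, ΔH = −8.00 kJ mol⁻¹)
    2 second intermediate → homo product (k = 0.00229 M⁻¹ s⁻¹, Ea = 63.0 kJ mol⁻¹)
    partner → second intermediate (k = 0.0132 s⁻¹, Ea = 64.0 kJ mol⁻¹)
    (constants at −20 °C)

In dawn, open intermediate was made 6.61 times faster than it was used up at 3.10 min, each step taken net, and 1.18 times faster at 8.00 min; at that time dawn's open share of 0.394 stands above the 0.370 read in green and just below the 0.407 that the equilibrium constant of the opening gives. The neighbouring flask, like dawn but kept at −50 °C, shows a smaller open share than dawn at 8.00 min, 0.153, with 85% of its substrate still there.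

The earlier runs and the new flask are calculated for an exercise; the scatter is artificial.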